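## The problem

The target (16) is a flavone: a 4H-chromen-4-one whose pyranone ring C is fused to the benzenoid ring A along C4a–C8a and carries the 4-hydroxy-2-methoxyphenyl ring B at C2. The molecule has no stereocentre, so nothing has to be set or relayed, and the whole difficulty is regiochemical. Ring A is pentasubstituted and fully differentiated: a hydrogen-bonded 5-OH, a 7-OMe, and a prenyl group at C8 between the 7-OMe and the ring oxygen. Phloroglucinol-based routes reach this pattern only by telling three oxygens apart and by steering a C-prenylation to C8 instead of the nearly equivalent C6. Ring B needs a free 4'-OH beside a 2'-OMe, so its phenol must be masked by something other than a methyl ether. The prenyl alkene is the fragile element: it does not survive hydrogenolysis, and strong protic or Lewis acids, halogens and peracids add to it, which limits the protecting group on O4' and every reagent used once the side chain is present. A short synthesis is possible because C5–C8 of ring A, with O5, O7 and the prenyl carbon attached, are the four carbons of a 4-substituted 1,3-dioxygenated butadiene at the acetoacetate oxidation level, while the C4a–C8a bond is the α,β-C=C of a monocyclic 4-pyranone. C8a, the enone β-carbon, can carry a leaving group and C4a carries a hydrogen, so a diene can be added across this bond and ring A aromatised by two eliminations with every substituent already in place.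

## Retrosynthesis

**16 from 15.** The last bond cut is the O–CH2 bond of a methoxymethyl acetal on O4', which leads back to 5-hydroxy-7-methoxy-2-[2-methoxy-4-(methoxymethoxy)phenyl]-8-prenylchromen-4-one (15). The acetal is preferred to a benzyl ether, whose hydrogenolysis would saturate the prenyl group, and to a silyl ether, which would not survive the ethoxide and dianion steps early in the route. The forward step must be an acid treatment mild enough to leave the trisubstituted alkene alone; no hydroxyl sits ortho to the prenyl group, so chroman formation is not possible.

**15 from 8 and 13.** Ring A is removed by cutting C4a–C5 and C8–C8a. This leads to 2-[2-methoxy-4-(methoxymethoxy)phenyl]-6-(methylsulfonyl)-4H-pyran-4-one (8) and (3Z)-1,3-dimethoxy-7-methyl-1-(trimethylsilyloxy)octa-1,3,6-triene (13), through the non-isolated adduct 14.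
- Against the neighbouring cuts through ring C, this one does not require a pre-formed, regiochemically pure prenylated phloroglucinol. The 5-OH, 7-OMe and 8-prenyl groups all come from an acyclic diene whose substitution is fixed by enolate chemistry.
- The simplification is large: a tricyclic compound with a pentasubstituted benzene becomes a disubstituted pyranone and an open-chain triene.
- The forward reaction must be a polarity-matched union. The nucleophilic C4 of the diene bonds to the sulfonyl-bearing pyranone C6 (future C8a), the ketene acetal carbon bonds to C5 (future C4a), and methanesulfinic acid and methanol are then lost.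

**13 from 9 and 10.** The O–Si bond of 13 is cut back to methyl (2E)-3-methoxy-7-methylocta-2,6-dienoate (12). The enol ether C–O bond of 12 is cut back to methyl 7-methyl-3-oxooct-6-enoate (11). The C4–C5 bond of 11 is cut back to methyl acetoacetate (9) and prenyl bromide (10). The prenyl group is therefore introduced by a C-alkylation that has only one possible site, before any ring exists. The forward steps must give γ-alkylation, O-methylation to the conjugated E enol ether, and γ-deprotonation with the chain turned away from C2.

**8 from 7.** The two S–O bonds are cut, leading to the sulfide 2-[2-methoxy-4-(methoxymethoxy)phenyl]-6-(methylsulfanyl)-4H-pyran-4-one (7). Sulfur is carried at the sulfide level through the basic steps because sulfone 8 is an electrophile. Oxidation is the last operation before the key step and takes place before the prenyl alkene is in the molecule.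

**7 from 6.** The O1–C6 bond of the pyranone is cut, giving the open ketene dithioacetal 1-[2-methoxy-4-(methoxymethoxy)phenyl]-5,5-bis(methylsulfanyl)pent-4-ene-1,3-dione (6). The forward step is an intramolecular vinylic substitution by the enol oxygen with loss of methanethiol. It must be run under acid weak enough to spare the acetal.

**6 from 1, 3 and 5.** The bond between the terminal carbon of the diketone and the dithioacetal carbon is cut, together with both S–CH3 bonds. This gives 1-[2-methoxy-4-(methoxymethoxy)phenyl]butane-1,3-dione (4) and carbon disulfide (5), which supplies the future C8a. Diketone 4 is cut at its C2–C3 bond into 1-[2-methoxy-4-(methoxymethoxy)phenyl]ethanone (2) and ethyl acetate (3). Ketone 2 is the methoxymethyl ether of 4'-hydroxy-2'-methoxyacetophenone (1), which already holds ring B with its two oxygens differentiated. The forward steps must give terminal, not central, functionalisation of the diketone, which calls for its dianion.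

## Roads not taken

**Alternative 1:** Here ring B is cut at C1'–C2' and C5'–C6', leaving 2-ethynyl-5,7-dimethoxy-8-(3-methylbut-2-enyl)chromen-4-one A1 and 1,1-dimethoxy-3-(trimethylsilyloxy)buta-1,3-diene A2. In the forward direction A2 adds across the alkyne and loss of methanol aromatises the new ring to 2-(4-hydroxy-2-methoxyphenyl)-5,7-dimethoxy-8-(3-methylbut-2-enyl)chromen-4-one A3. Cleavage of the 5-OMe would finish the synthesis.
- Merits: the two oxygens of ring B are differentiated by construction, ring B needs no protecting group, and A2 is a more ordinary diene than 13.
- Weak points: the plan builds the ring that can be bought (ring B is contained in 1) and leaves the real problem to classical chemistry, since A1 still needs the 5,7-dioxygenated 8-prenyl ring A with its C6/C8 ambiguity. The alkyne of A1 is activated only vinylogously through C2=C3, and A2 may add to C2 of the chromone instead. The final 5-O-demethylation needs a boron or aluminium halide in the presence of the prenyl alkene.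
- Comparison: Alternative 1 is the better road for ring B. The chosen plan has to set against this that it solves ring A and ends with one mild acetal cleavage. Neither key step has been tested on its substrate class, so Alternative 1 has no advantage in certainty.

**Alternative 2:** Here ring C is cut at C4–C4a, leading to (2Z)-3-[4-(benzyloxy)-2-methoxyphenyl]-3-[3,5-dimethoxy-2-(3-methylbut-2-enyl)phenoxy]prop-2-enoic acid A4. Its acid chloride would acylate the only free ortho position of the phenoxy ring to give 2-[4-(benzyloxy)-2-methoxyphenyl]-5,7-dimethoxy-8-(3-methylbut-2-enyl)chromen-4-one A5.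
- Merits: every step is of a known type, the route is convergent, and the site of ring closure is unambiguous.
- Weak points: the phenoxy half of A4 again requires a C-prenylation directed between two oxygens of a phloroglucinol derivative. Forming the acid chloride and running a Friedel–Crafts acylation expose the prenyl alkene to HCl and Lewis acid. A5 then needs two ether cleavages, a debenzylation that cannot be a hydrogenolysis and a 5-O-demethylation, both with Lewis acids.
- Comparison: Alternative 2 is clearly ahead in the reliability of its key step. The chosen plan has to set against this that the prenyl group is placed by an alkylation with a single possible site, that O5 and O7 are differentiated from the start, and that no Lewis acid is used once the alkene is present.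

**Alternative 3:** Here ring A is cut at C5–C6, leading to methyl 6-[2-methoxy-4-(methoxymethoxy)phenyl]-2-(6-methyl-2-oxohept-5-en-3-yl)-4-oxo-4H-pyran-3-carboxylate A6. Its dianion would close ring A by Claisen condensation of the methyl ketone onto the ester to give 5,7-dihydroxy-2-[2-methoxy-4-(methoxymethoxy)phenyl]-8-(3-methylbut-2-enyl)chromen-4-one A7. Selective methylation of the free 7-OH of A7 would give 15.
- Merits: the closure is of the well-known polyketide type, the regiochemistry is fixed by the skeleton of A6, and the end game is the same mild one.
- Weak points: A6 is a fully substituted pyranone with an ester at C3 and a branched ketone chain at C2. Making it takes more steps than 8 and 13 together, and it needs its own C–C bond formation at a pyranone carbon. The dianion conditions may open the pyranone ring. One more step is needed for the methylation.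
- Comparison: Alternative 3 is ahead on the precedent for the ring closure and equal in regiocontrol. The chosen plan has to set against this its convergence: two fragments of five and three steps are joined in one operation with the 7-OMe already in place. The kinship is used, since the fallback for the key step closes ring A by a Claisen condensation of the same family.

Key step: step 9

Remarks on the chemistry:
- Compound 1 is taken as a purchasable acetophenone.
- In 13 the C5 methylene must lie trans to C2 across C3=C4 so that the s-cis conformer is accessible. Because the 3-methoxy oxygen outranks C2, this isomer is 3Z. The geometry of the ketene acetal C1=C2 is not defined and has no influence on the product.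

## Route

Step 1
Reactants: 1 4'-hydroxy-2'-methoxyacetophenone
Product: 2 1-[2-methoxy-4-(methoxymethoxy)phenyl]ethan-1-one
Conditions: MOMCl, K2CO3, acetone, 0 °C to rt
Reagents that add atoms: chloromethyl methyl ether (MOMCl), COCCl
Why: Williamson-type O-alkylation of the acidic para-acyl phenol; the acetal should resist the enolate, dianion and peracid steps and is removable at the end by mild acid without touching the prenyl alkene.

Step 2
Reactants: 2 1-[2-methoxy-4-(methoxymethoxy)phenyl]ethan-1-one; 3 ethyl acetate (excess)
Product: 4 1-[2-methoxy-4-(methoxymethoxy)phenyl]butane-1,3-dione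
Conditions: NaH (2.5 equiv), THF, reflux; aq NH4Cl
Reagents that add atoms: none
Why: Crossed Claisen condensation of the aryl methyl ketone enolate with ethyl acetate, driven to completion by formation of the sodium diketonate; the aryl ethers are inert to NaH.

Step 3
Reactants: 4 1-[2-methoxy-4-(methoxymethoxy)phenyl]butane-1,3-dione; 5 carbon disulfide
Product: 6 1-[2-methoxy-4-(methoxymethoxy)phenyl]-5,5-bis(methylsulfanyl)pent-4-ene-1,3-dione
Conditions: LiN(iPr)2 (2.2 equiv), THF, −78 to 0 °C; CS2, −78 °C; MeI (2.2 equiv), −78 °C to rt
Reagents that add atoms: iodomethane (MeI), CI
Why: The 1,3-diketone dianion reacts at its terminal, more basic carbon with the heterocumulene, as it does in alkylation and carboxylation, and the β-oxo dithiocarboxylate is S-methylated twice in the standard CS2/MeI ketene dithioacetal synthesis; two equivalents each of base and MeI leave a neutral product, so C-methylation at C2 should stay minor.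

Step 4
Reactants: 6 1-[2-methoxy-4-(methoxymethoxy)phenyl]-5,5-bis(methylsulfanyl)pent-4-ene-1,3-dione
Product: 7 2-[2-methoxy-4-(methoxymethoxy)phenyl]-6-(methylsulfanyl)-4H-pyran-4-one
Conditions: PPTS (0.1 equiv), PhMe, 90 °C, N2 sweep
Reagents that add atoms: none
Why: Acid-catalysed intramolecular vinylic substitution (addition–elimination): the enol oxygen adds 6-endo to the protonated push–pull ketene dithioacetal carbon and methanethiol is expelled, the known way from α-oxo ketene dithioacetals with a pendant hydroxyl to 2-(methylsulfanyl)pyranones and chromones; a pyridinium acid in a non-hydroxylic solvent should be too weak to cleave the aryl acetal.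

Step 5
Reactants: 7 2-[2-methoxy-4-(methoxymethoxy)phenyl]-6-(methylsulfanyl)-4H-pyran-4-one
Product: 8 2-[2-methoxy-4-(methoxymethoxy)phenyl]-6-(methylsulfonyl)-4H-pyran-4-one
Conditions: mCPBA (2.3 equiv), CH2Cl2, 0 °C to rt
Reagents that add atoms: 3-chloroperbenzoic acid (mCPBA), OOC(=O)c1cccc(Cl)c1
Why: Peracid oxidation of the sulfide through the sulfoxide to the sulfone, as established for 2-(methylsulfanyl)chromones; the electron-poor pyranone double bonds and the aryl ethers are not attacked, and the absence of a nucleophilic solvent protects the electrophilic product.

Step 6
Reactants: 9 methyl acetoacetate; 10 prenyl bromide (1-bromo-3-methylbut-2-ene)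
Product: 11 methyl 7-methyl-3-oxooct-6-enoate
Conditions: NaH, THF, 0 °C; n-BuLi, 0 °C; then 10, 0 °C to rt; aq NH4Cl
Reagents that add atoms: none
Why: γ-Alkylation of the acetoacetate dianion, which reacts at its terminal carbon by SN2 displacement at the primary allylic carbon of the bromide.

Step 7
Reactants: 11 methyl 7-methyl-3-oxooct-6-enoate
Product: 12 methyl (2E)-3-methoxy-7-methylocta-2,6-dienoate
Conditions: HC(OMe)3, H2SO4 (cat.), MeOH, rt; then distillation
Reagents that add atoms: trimethyl orthoformate, COC(OC)OC; methanol, CO
Why: Acid-catalysed ketalisation with the orthoformate and loss of methanol gives the conjugated β-methoxy enoate as its thermodynamic E isomer (OMe trans to the ester), the standard preparation of such enol ethers; the isolated trisubstituted alkene should not add methanol under catalytic acid at room temperature.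

Step 8
Reactants: 12 methyl (2E)-3-methoxy-7-methylocta-2,6-dienoate
Product: 13 (3Z)-1,3-dimethoxy-7-methyl-1-(trimethylsilyloxy)octa-1,3,6-triene
Conditions: LiN(iPr)2, THF, −78 °C; TMSCl, −78 °C to rt; non-aqueous work-up, used at once
Reagents that add atoms: chlorotrimethylsilane (TMSCl), C[Si](C)(C)Cl
Why: Ester-directed γ-deprotonation of the E enoate (the C4 methylene is cis to the ester carbonyl) and O-silylation of the dienolate, the standard route to 1,3-dimethoxy-1-silyloxydienes; the chain on C4 is expected to turn away from C2, which is the 3Z geometry that permits the s-cis conformer.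

Step 9
Reactants: 8 2-[2-methoxy-4-(methoxymethoxy)phenyl]-6-(methylsulfonyl)-4H-pyran-4-one; 13 (3Z)-1,3-dimethoxy-7-methyl-1-(trimethylsilyloxy)octa-1,3,6-triene
Product: 15 5-hydroxy-7-methoxy-2-[2-methoxy-4-(methoxymethoxy)phenyl]-8-(3-methylbut-2-enyl)-4H-chromen-4-one, via tetrahydrochromenone cycloadduct 14 (not isolated)
Conditions: 13 (2.5 equiv), PhMe, 90 °C, sealed tube; then 1 M HCl, THF, 0 °C
Reagents that add atoms: none
Why: Proposed new method: the nucleophilic C4 terminus of the diene should attack pyranone C6 (future C8a), the carbon at which 4-pyranones and 2-sulfonylchromones accept nucleophiles, and the ketene acetal carbon then bonds to the enone α-carbon (future C4a), either in one asynchronous [4+2] event or by Mukaiyama–Michael addition followed by collapse of the enolate/silyloxycarbenium zwitterion in a 6-(enolexo)-exo-trig closure; both paths close ring A as a six-membered carbocycle and give the cis-fused adduct 14. Loss of methanesulfinate from C8a (C4a–H is α to the ketone and O1 assists ionisation) restores the pyranone, and the acid work-up removes methanol from the C5 ketal and the silyl group, so ring A aromatises to the 5-hydroxy-7-methoxy-8-prenyl arene. The closest known reaction types are the benzannulation of 1,3-dimethoxy-1-silyloxydienes with halogenated quinones (polarity-controlled regiochemistry, aromatisation by loss of HX and methanol), the Diels–Alder reactions of 3-acyl- and 3-cyanochromones with silyloxydienes that give xanthones, and the addition of silyl ketene acetals to C2 of silyl-activated chromones; a monocyclic pyranone C=C flanked by carbonyl and sulfonyl has not been used as the dienophile. The four stereocentres of 14 (C4a, C5, C8, C8a) are erased on aromatisation, so no stereocontrol is needed. The step needs regioselectivity, C4 of the diene to C8a and not to C4a, which the enone polarity and the oxygen- and sulfonyl-substituted C6 should secure, and site selectivity for the C5=C6 bond of the pyranone over C2=C3, which carries the electron-rich aryl group and no activating group. The diene is used in excess because the sulfinic acid set free destroys one equivalent of it.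

Step 10
Reactants: 15 5-hydroxy-7-methoxy-2-[2-methoxy-4-(methoxymethoxy)phenyl]-8-(3-methylbut-2-enyl)-4H-chromen-4-one
Product: 16 5-hydroxy-2-(4-hydroxy-2-methoxyphenyl)-7-methoxy-8-(3-methylbut-2-enyl)-4H-chromen-4-one
Conditions: HCl (3 M aq), MeOH–THF, 45 °C
Reagents that add atoms: none
Why: Acid-catalysed methanolysis of the aryl methoxymethyl acetal; the prenyl group has no ortho hydroxyl to cyclise onto, and the chelated 5-OH, the methyl ethers and the pyranone are inert under these conditions.

## Compound list

1 | 4'-hydroxy-2'-methoxyacetophenone | CC(=O)c1ccc(O)cc1OC | starting material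
2 | 1-[2-methoxy-4-(methoxymethoxy)phenyl]ethan-1-one | CC(=O)c1ccc(OCOC)cc1OC | intermediate
3 | ethyl acetate | CCOC(C)=O | starting material
4 | 1-[2-methoxy-4-(methoxymethoxy)phenyl]butane-1,3-dione | CC(=O)CC(=O)c1ccc(OCOC)cc1OC | intermediate
5 | carbon disulfide | S=C=S | starting material
6 | 1-[2-methoxy-4-(methoxymethoxy)phenyl]-5,5-bis(methylsulfanyl)pent-4-ene-1,3-dione | COCOc1ccc(c(OC)c1)C(=O)CC(=O)C=C(SC)SC | intermediate
7 | 2-[2-methoxy-4-(methoxymethoxy)phenyl]-6-(methylsulfanyl)-4H-pyran-4-one | COCOc1ccc(c(OC)c1)-c1cc(=O)cc(SC)o1 | intermediate
8 | 2-[2-methoxy-4-(methoxymethoxy)phenyl]-6-(methylsulfonyl)-4H-pyran-4-one | COCOc1ccc(c(OC)c1)-c1cc(=O)cc(o1)S(C)(=O)=O | intermediate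
9 | methyl acetoacetate | COC(=O)CC(C)=O | starting material
10 | prenyl bromide (1-bromo-3-methylbut-2-ene) | CC(C)=CCBr | starting material
11 | methyl 7-methyl-3-oxooct-6-enoate | COC(=O)CC(=O)CCC=C(C)C | intermediate
12 | methyl (2E)-3-methoxy-7-methylocta-2,6-dienoate | COC(=O)/C=C(/OC)CCC=C(C)C | intermediate
13 | (3Z)-1,3-dimethoxy-7-methyl-1-(trimethylsilyloxy)octa-1,3,6-triene (C1=C2 geometry undefined) | COC(O[Si](C)(C)C)=C/C(OC)=C/CC=C(C)C | intermediate
14 | 5,7-dimethoxy-2-[2-methoxy-4-(methoxymethoxy)phenyl]-8-(3-methylbut-2-enyl)-8a-(methylsulfonyl)-5-(trimethylsilyloxy)-4a,5,8,8a-tetrahydro-4H-chromen-4-one (cis-fused, racemic, C5 and C8 undefined; all stereocentres lost in the same step) | COCOc1ccc(c(OC)c1)C1=CC(=O)C2C(OC)(O[Si](C)(C)C)C=C(OC)C(CC=C(C)C)C2(O1)S(C)(=O)=O | intermediate (not isolated)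
15 | 5-hydroxy-7-methoxy-2-[2-methoxy-4-(methoxymethoxy)phenyl]-8-(3-methylbut-2-enyl)-4H-chromen-4-one | COCOc1ccc(c(OC)c1)-c1cc(=O)c2c(O)cc(OC)c(CC=C(C)C)c2o1 | intermediate
16 | 5-hydroxy-2-(4-hydroxy-2-methoxyphenyl)-7-methoxy-8-(3-methylbut-2-enyl)-4H-chromen-4-one | COc1cc(O)ccc1-c1cc(=O)c2c(O)cc(OC)c(CC=C(C)C)c2o1 | target

## Step count and risks

Total step count: 10. Longest linear sequence: 7 steps (steps 1, 2, 3, 4, 5, 9, 10, from 1). The diene branch (steps 6–8) has 3 steps.

**Step 9 (key step, proposed new method).**
- What may go wrong: addition may be too slow at the weakly dienophilic pyranone double bond, so that the acid-labile diene is consumed by protonation first. Alternatively the first-formed zwitterion may expel sulfinate before the second bond forms, so the reaction stops at open-chain substitution.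
- Fallback, from 8 and 11, returning at 15, using known reaction types: the dianion of 11 (NaH, then n-BuLi, THF) is added to 8 at −78 °C. Addition–elimination at the sulfonyl-bearing carbon, the established substitution mode of 2-sulfonyl pyranones and chromones, should give racemic methyl 4-{6-[2-methoxy-4-(methoxymethoxy)phenyl]-4-oxo-4H-pyran-2-yl}-7-methyl-3-oxooct-6-enoate F1. Mg(OMe)2 in MeOH at reflux should then close ring A by intramolecular Claisen condensation of the vinylogous enolate carbon (pyranone C5) onto the ester, in the manner of base-induced polyketo ester aromatisations. The competing aldol mode is geometrically impossible here. The product is 5,7-dihydroxy-2-[2-methoxy-4-(methoxymethoxy)phenyl]-8-(3-methylbut-2-enyl)-4H-chromen-4-one F2 (identical with A7). Selective methylation of the unchelated 7-OH (MeI, 1.1 equiv, K2CO3, acetone, rt) leads back to 15.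

**Step 3.**
- What may go wrong: proton transfer from the acidic CS2 adduct to unreacted dianion would cap the conversion, and C-methylation at C2 of the diketonate may compete with the second S-methylation.
- Fallback, from 4 and 5, returning at 7: the dianion of 4 is treated with CS2 alone and the mixture is acidified with acetic acid. The dithiocarboxylic acid should close onto the enol oxygen with loss of hydrogen sulfide to give 4-hydroxy-6-[2-methoxy-4-(methoxymethoxy)phenyl]-2H-pyran-2-thione F3. S-Methylation of the thione (MeI, K2CO3, acetone, rt) follows the known conversion of 4-hydroxy-2-thiocoumarins into 2-(alkylsulfanyl)chromones and gives 7 directly. Methyl iodide never meets a carbon nucleophile, and 6 and step 4 are bypassed.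

**Step 4.**
- What may go wrong: ring closure may be slow under the weak acid, or the methoxymethyl acetal may be lost, because the methanethiol set free can accept the methoxymethyl cation.
- Fallback, from 6, returning at 7: the closure is run in CF3CO2H/CH2Cl2 at rt, accepting cleavage of the acetal, to give 2-(4-hydroxy-2-methoxyphenyl)-6-(methylsulfanyl)-4H-pyran-4-one F4. The phenol is then protected again with MOMCl and K2CO3 in acetone to give 7.

**Step 8.**
- What may go wrong: deprotonation may give the C3=C4 geometry with the chain cis to C2, which blocks the s-cis conformer, or the ketene acetal may hydrolyse during isolation.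

## Further compounds

F1 | step 9 | methyl 4-{6-[2-methoxy-4-(methoxymethoxy)phenyl]-4-oxo-4H-pyran-2-yl}-7-methyl-3-oxooct-6-enoate (racemic) | COCOc1ccc(c(OC)c1)-c1cc(=O)cc(o1)C(CC=C(C)C)C(=O)CC(=O)OC
F2 | step 9 | 5,7-dihydroxy-2-[2-methoxy-4-(methoxymethoxy)phenyl]-8-(3-methylbut-2-enyl)-4H-chromen-4-one | COCOc1ccc(c(OC)c1)-c1cc(=O)c2c(O)cc(O)c(CC=C(C)C)c2o1
F3 | step 3 | 4-hydroxy-6-[2-methoxy-4-(methoxymethoxy)phenyl]-2H-pyran-2-thione | COCOc1ccc(c(OC)c1)-c1cc(O)cc(=S)o1
F4 | step 4 | 2-(4-hydroxy-2-methoxyphenyl)-6-(methylsulfanyl)-4H-pyran-4-one | COc1cc(O)ccc1-c1cc(=O)cc(SC)o1
A1 | alternative 1 | 2-ethynyl-5,7-dimethoxy-8-(3-methylbut-2-enyl)chromen-4-one | COc1cc(OC)c(CC=C(C)C)c2oc(C#C)cc(=O)c12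
A2 | alternative 1 | 1,1-dimethoxy-3-(trimethylsilyloxy)buta-1,3-diene | COC(OC)=CC(=C)O[Si](C)(C)C
A3 | alternative 1 | 2-(4-hydroxy-2-methoxyphenyl)-5,7-dimethoxy-8-(3-methylbut-2-enyl)chromen-4-one | COc1cc(OC)c(CC=C(C)C)c2oc(-c3ccc(O)cc3OC)cc(=O)c12
A4 | alternative 2 | (2Z)-3-[4-(benzyloxy)-2-methoxyphenyl]-3-[3,5-dimethoxy-2-(3-methylbut-2-enyl)phenoxy]prop-2-enoic acid | OC(=O)/C=C(\Oc1cc(OC)cc(OC)c1CC=C(C)C)c1ccc(OCc2ccccc2)cc1OC
A5 | alternative 2 | 2-[4-(benzyloxy)-2-methoxyphenyl]-5,7-dimethoxy-8-(3-methylbut-2-enyl)chromen-4-one | COc1cc(OCc2ccccc2)ccc1-c1cc(=O)c2c(OC)cc(OC)c(CC=C(C)C)c2o1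
A6 | alternative 3 | methyl 6-[2-methoxy-4-(methoxymethoxy)phenyl]-2-(6-methyl-2-oxohept-5-en-3-yl)-4-oxo-4H-pyran-3-carboxylate | COCOc1ccc(c(OC)c1)-c1cc(=O)c(C(=O)OC)c(o1)C(CC=C(C)C)C(C)=O
A7 | alternative 3 | 5,7-dihydroxy-2-[2-methoxy-4-(methoxymethoxy)phenyl]-8-(3-methylbut-2-enyl)chromen-4-one | COCOc1ccc(c(OC)c1)-c1cc(=O)c2c(O)cc(O)c(CC=C(C)C)c2o1
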